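**Plan**

1. The target is unit 1 (a 7-methoxy-5-hydroxyflavone: benzo ring A, pyranone ring C, 4-hydroxyphenyl ring B) bonded at C3′ of ring B to C3 of unit 2, a 5,7-dihydroxy-2-(4-hydroxyphenyl)chromen-4-one.
2. Retrosynthetic cuts, in order: the four O–isopropyl bonds and the C5 O–methyl bond of unit 1; C4–C4a of unit 1 (ring C opened to a (Z)-3-aryl-3-(3,5-dimethoxyphenoxy)acrylic acid); the aryl ether O1–C2 bond (phenol plus arylpropiolate); the C3–C4 and C2–C3 bonds of unit 1 (carboxylation of a terminal alkyne, then desilylation) and the C2–C1′ bond to ring B (Sonogashira on an aryl bromide); the unit 2 pyranone at O1–C2 and C2–C3 (deoxybenzoin plus aroyl chloride); the deoxybenzoin aryl–CO bond (phloroglucinol plus arylacetic acid).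
3. Enabling feature: C4a of unit 1 is ortho to O1 and ortho/para to the C5 and C7 oxygens of ring A, so a symmetric 3,5-dimethoxyphenyl ether has two equivalent, strongly activated ortho carbons for acylation. The C5 oxygen then lies peri to the C4 carbonyl, so its methyl group can be removed by chelation while the C7 methyl stays.
4. Forward order: deoxybenzoin, then the unit 2 pyranone, then alkyne and propiolate on ring B, then the aryloxyacrylate, then ring C of unit 1 by Friedel–Crafts acylation, then global dealkylation.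
5. Stereochemistry: the target has no stereocentre. The only stereo element on the route is the Z alkene of the acrylate (aryloxy cis to carboxyl), set by anti addition of the phenol across the alkyne and consumed in the ring closure.

Key step: step 12

Remark: the target carries no stereodescriptor, so the C3–C3′ biaryl axis between the units is taken as configurationally undefined and no stereocontrol is planned; isopropyl is used on every oxygen that must end as free OH.

**Route**

Step 1
Reactants: 1 2-hydroxyphenylacetic acid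
Product: 2 5-bromo-2-hydroxyphenylacetic acid
Conditions: NBS, MeCN, 0 °C → rt
Reagents that add atoms: N-bromosuccinimide, O=C1CCC(=O)N1Br
Why: Electrophilic aromatic bromination in which the hydroxyl group directs to its free para position (C5), polar MeCN favouring para monobromination of phenols.

Step 2
Reactants: 2 5-bromo-2-hydroxyphenylacetic acid
Product: 4 2-(5-bromo-2-isopropoxyphenyl)acetic acid, via isopropyl ester 3 (not isolated)
Conditions: 2-bromopropane, K2CO3, DMF, 60 °C; then aq. NaOH, MeOH, 60 °C; HCl to pH 2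
Reagents that add atoms: 2-bromopropane, CC(C)Br; sodium hydroxide, [Na+].[OH-]
Why: Williamson alkylation of phenoxide and carboxylate followed by saponification of the isopropyl ester, which leaves the aryl isopropyl ether untouched.

Step 3
Reactants: 4 2-(5-bromo-2-isopropoxyphenyl)acetic acid; 5 phloroglucinol
Product: 6 2-(5-bromo-2-isopropoxyphenyl)-1-(2,4,6-trihydroxyphenyl)ethan-1-one
Conditions: BF3·OEt2 (neat), 70 °C; then ice-water
Reagents that add atoms: none
Why: Friedel–Crafts C-acylation of the threefold-symmetric triol by the BF3-activated acid should give one regioisomer, the chelated ketone being deactivated toward a second acylation and BF3 offering no nucleophilic halide to cleave the isopropyl ether.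

Step 4
Reactants: 6 2-(5-bromo-2-isopropoxyphenyl)-1-(2,4,6-trihydroxyphenyl)ethan-1-one
Product: 7 2-(5-bromo-2-isopropoxyphenyl)-1-(2-hydroxy-4,6-diisopropoxyphenyl)ethan-1-one
Conditions: 2-bromopropane (2.4 equiv), K2CO3, DMF, 50 °C
Reagents that add atoms: 2-bromopropane, CC(C)Br
Why: Williamson etherification that should stop at the diether because the last hydroxyl is hydrogen-bonded to the ketone and is the least nucleophilic.

Step 5
Reactants: 8 4-isopropoxybenzoic acid
Product: 9 4-isopropoxybenzoyl chloride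
Conditions: (COCl)2, DMF (cat.), CH2Cl2, 0 °C → rt
Reagents that add atoms: oxalyl chloride, O=C(Cl)C(=O)Cl
Why: Acid chloride formation through the Vilsmeier-type chloroiminium catalyst, with only gaseous by-products.

Step 6
Reactants: 7 2-(5-bromo-2-isopropoxyphenyl)-1-(2-hydroxy-4,6-diisopropoxyphenyl)ethan-1-one; 9 4-isopropoxybenzoyl chloride
Product: 12 3-(5-bromo-2-isopropoxyphenyl)-5,7-diisopropoxy-2-(4-isopropoxyphenyl)-4H-chromen-4-one, via O-aroyl ester 10 (not isolated), via 1,3-diketone 11 (not isolated)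
Conditions: DBU, pyridine, 0 → 90 °C; then p-TsOH·H2O (cat.), toluene, 90 °C
Reagents that add atoms: none
Why: O-aroylation of the phenol, Baker–Venkataraman O-to-C acyl transfer to the benzylic enolate and acid-catalysed cyclodehydration of the 1,3-diketone build the 2,3-diarylchromone, a sequence established for 2-hydroxydeoxybenzoins and aroyl chlorides.

Step 7
Reactants: 12 3-(5-bromo-2-isopropoxyphenyl)-5,7-diisopropoxy-2-(4-isopropoxyphenyl)-4H-chromen-4-one; 13 ethynyltrimethylsilane
Product: 14 5,7-diisopropoxy-2-(4-isopropoxyphenyl)-3-{2-isopropoxy-5-[(trimethylsilyl)ethynyl]phenyl}-4H-chromen-4-one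
Conditions: PdCl2(PhCN)2 (3 mol%), P(t-Bu)3·HBF4 (6 mol%), CuI (2 mol%), i-Pr2NH, 1,4-dioxane, rt → 45 °C
Reagents that add atoms: none
Why: Sonogashira coupling in which the electron-rich aryl bromide adds oxidatively to zerovalent palladium bearing the bulky trialkylphosphine and the alkynylcopper transmetallates, the chromone and ethers being inert.

Step 8
Reactants: 14 5,7-diisopropoxy-2-(4-isopropoxyphenyl)-3-{2-isopropoxy-5-[(trimethylsilyl)ethynyl]phenyl}-4H-chromen-4-one
Product: 15 3-(5-ethynyl-2-isopropoxyphenyl)-5,7-diisopropoxy-2-(4-isopropoxyphenyl)-4H-chromen-4-one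
Conditions: K2CO3 (cat.), MeOH/THF, rt
Reagents that add atoms: none
Why: Methoxide-induced protodesilylation of the alkynylsilane, mild enough to leave the chromone intact.

Step 9
Reactants: 15 3-(5-ethynyl-2-isopropoxyphenyl)-5,7-diisopropoxy-2-(4-isopropoxyphenyl)-4H-chromen-4-one
Product: 17 methyl 3-{3-[5,7-diisopropoxy-2-(4-isopropoxyphenyl)-4-oxo-4H-chromen-3-yl]-4-isopropoxyphenyl}propiolate, via potassium propiolate salt 16 (not isolated)
Conditions: CO2 (1 atm), CuCl (5 mol%), TMEDA (5 mol%), K2CO3, DMF, rt; then MeI, rt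
Reagents that add atoms: carbon dioxide, O=C=O; iodomethane, CI
Why: CuCl-catalysed carboxylation of the terminal alkyne (CO2 insertion into the alkynylcopper) followed by SN2 methylation of the carboxylate in the same flask, a known one-pot route to alkyl arylpropiolates.

Step 10
Reactants: 17 methyl 3-{3-[5,7-diisopropoxy-2-(4-isopropoxyphenyl)-4-oxo-4H-chromen-3-yl]-4-isopropoxyphenyl}propiolate; 18 3,5-dimethoxyphenol
Product: 19 methyl (Z)-3-(3,5-dimethoxyphenoxy)-3-{3-[5,7-diisopropoxy-2-(4-isopropoxyphenyl)-4-oxo-4H-chromen-3-yl]-4-isopropoxyphenyl}acrylate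
Conditions: K2CO3 (0.5 equiv), DMF, 80 °C
Reagents that add atoms: none
Why: Oxa-Michael addition of the phenoxide to the ynoate with anti protonation of the allenolate, which places the aryloxy group cis to the ester (Z), the geometry that is also the less crowded one.

Step 11
Reactants: 19 methyl (Z)-3-(3,5-dimethoxyphenoxy)-3-{3-[5,7-diisopropoxy-2-(4-isopropoxyphenyl)-4-oxo-4H-chromen-3-yl]-4-isopropoxyphenyl}acrylate
Product: 20 (Z)-3-(3,5-dimethoxyphenoxy)-3-{3-[5,7-diisopropoxy-2-(4-isopropoxyphenyl)-4-oxo-4H-chromen-3-yl]-4-isopropoxyphenyl}acrylic acid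
Conditions: LiOH·H2O, THF/MeOH/H2O, rt; then cold 1 M HCl to pH 3
Reagents that add atoms: lithium hydroxide, [Li+].[OH-]
Why: Saponification at the ester carbonyl should outrun attack at the crowded, donor-substituted β-carbon, so the aryl enol ether and the alkene geometry are kept.

Step 12
Reactants: 20 (Z)-3-(3,5-dimethoxyphenoxy)-3-{3-[5,7-diisopropoxy-2-(4-isopropoxyphenyl)-4-oxo-4H-chromen-3-yl]-4-isopropoxyphenyl}acrylic acid
Product: 22 2-{3-[5,7-diisopropoxy-2-(4-isopropoxyphenyl)-4-oxo-4H-chromen-3-yl]-4-isopropoxyphenyl}-5,7-dimethoxy-4H-chromen-4-one, via mixed trifluoroacetic anhydride 21 (not isolated)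
Conditions: TFAA (3 equiv), CH2Cl2, 0 °C → rt; then aq. NaHCO3
Reagents that add atoms: none
Why: Trifluoroacetic anhydride converts the acid into mixed anhydride 21, which (directly or after ionisation to an acylium ion stabilised by the β-aryloxy and β-aryl donors) attacks the carbon of the 3,5-dimethoxyphenyl ether that is ortho to the ether oxygen, ortho to one methoxy group and para to the other, and the Wheland intermediate loses a proton to give the pyranone. The closest known reaction types are the acid-mediated cyclisation of β-aryloxycinnamic acids to flavones and the trifluoroacetic anhydride-mediated intramolecular Friedel–Crafts acylation of aryloxy acids. Ring C of unit 1 closes by forming C4–C4a in a 6-exo-trig attack of the arene on the acyl carbon, an electrophilic aromatic substitution that creates no stereocentre. Regioselectivity is not in question because the two ortho carbons of the symmetric aryl ether are equivalent and the carbon between the methoxy groups cannot reach the acyl group. The cis relation of aryloxy and carboxyl that the closure needs is already present in the Z acid, and any E isomer should equilibrate through α-protonation by the trifluoroacetic acid released. Chemoselectivity rests on intramolecularity and on deactivation of the unit 2 rings by their chromone carbonyl, while the isopropyl ethers should tolerate trifluoroacetic acid at room temperature.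

Step 13
Reactants: 22 2-{3-[5,7-diisopropoxy-2-(4-isopropoxyphenyl)-4-oxo-4H-chromen-3-yl]-4-isopropoxyphenyl}-5,7-dimethoxy-4H-chromen-4-one
Product: 23 5-hydroxy-2-{4-hydroxy-3-[5,7-dihydroxy-2-(4-hydroxyphenyl)-4-oxo-4H-chromen-3-yl]phenyl}-7-methoxy-4H-chromen-4-one
Conditions: BCl3 (1 M in CH2Cl2, 12 equiv), CH2Cl2, −78 °C → rt; then H2O
Reagents that add atoms: none
Why: Lewis-acid ether cleavage in which BCl3 removes the four secondary isopropyl groups as 2-chloropropane and, through the six-membered chelate with the C4 carbonyl, the peri C5 methyl group of unit 1, whereas the unchelated C7 methyl ether should not be cleaved at or below room temperature.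

**Compound list**

1 | 2-hydroxyphenylacetic acid | OC(=O)Cc1ccccc1O | starting material
2 | 5-bromo-2-hydroxyphenylacetic acid | OC(=O)Cc1cc(Br)ccc1O | intermediate
3 | isopropyl 2-(5-bromo-2-isopropoxyphenyl)acetate (not isolated) | CC(C)OC(=O)Cc1cc(Br)ccc1OC(C)C | intermediate
4 | 2-(5-bromo-2-isopropoxyphenyl)acetic acid | OC(=O)Cc1cc(Br)ccc1OC(C)C | intermediate
5 | phloroglucinol | Oc1cc(O)cc(O)c1 | starting material
6 | 2-(5-bromo-2-isopropoxyphenyl)-1-(2,4,6-trihydroxyphenyl)ethan-1-one | O=C(Cc1cc(Br)ccc1OC(C)C)c1c(O)cc(O)cc1O | intermediate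
7 | 2-(5-bromo-2-isopropoxyphenyl)-1-(2-hydroxy-4,6-diisopropoxyphenyl)ethan-1-one | O=C(Cc1cc(Br)ccc1OC(C)C)c1c(O)cc(OC(C)C)cc1OC(C)C | intermediate
8 | 4-isopropoxybenzoic acid | CC(C)Oc1ccc(C(=O)O)cc1 | starting material
9 | 4-isopropoxybenzoyl chloride | CC(C)Oc1ccc(C(=O)Cl)cc1 | intermediate
10 | 2-[2-(5-bromo-2-isopropoxyphenyl)acetyl]-3,5-diisopropoxyphenyl 4-isopropoxybenzoate (O-aroyl ester, not isolated) | O=C(Cc1cc(Br)ccc1OC(C)C)c1c(OC(=O)c2ccc(OC(C)C)cc2)cc(OC(C)C)cc1OC(C)C | intermediate
11 | 2-(5-bromo-2-isopropoxyphenyl)-1-(2-hydroxy-4,6-diisopropoxyphenyl)-3-(4-isopropoxyphenyl)propane-1,3-dione (racemic, enolisable, not isolated) | O=C(c1ccc(OC(C)C)cc1)C(c1cc(Br)ccc1OC(C)C)C(=O)c1c(O)cc(OC(C)C)cc1OC(C)C | intermediate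
12 | 3-(5-bromo-2-isopropoxyphenyl)-5,7-diisopropoxy-2-(4-isopropoxyphenyl)-4H-chromen-4-one | CC(C)Oc1ccc(Br)cc1-c1c(-c2ccc(OC(C)C)cc2)oc2cc(OC(C)C)cc(OC(C)C)c2c1=O | intermediate
13 | ethynyltrimethylsilane | C#C[Si](C)(C)C | starting material
14 | 5,7-diisopropoxy-2-(4-isopropoxyphenyl)-3-{2-isopropoxy-5-[(trimethylsilyl)ethynyl]phenyl}-4H-chromen-4-one | CC(C)Oc1ccc(C#C[Si](C)(C)C)cc1-c1c(-c2ccc(OC(C)C)cc2)oc2cc(OC(C)C)cc(OC(C)C)c2c1=O | intermediate
15 | 3-(5-ethynyl-2-isopropoxyphenyl)-5,7-diisopropoxy-2-(4-isopropoxyphenyl)-4H-chromen-4-one | CC(C)Oc1ccc(C#C)cc1-c1c(-c2ccc(OC(C)C)cc2)oc2cc(OC(C)C)cc(OC(C)C)c2c1=O | intermediate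
16 | potassium 3-{3-[5,7-diisopropoxy-2-(4-isopropoxyphenyl)-4-oxo-4H-chromen-3-yl]-4-isopropoxyphenyl}propiolate (not isolated) | CC(C)Oc1ccc(C#CC(=O)[O-])cc1-c1c(-c2ccc(OC(C)C)cc2)oc2cc(OC(C)C)cc(OC(C)C)c2c1=O.[K+] | intermediate
17 | methyl 3-{3-[5,7-diisopropoxy-2-(4-isopropoxyphenyl)-4-oxo-4H-chromen-3-yl]-4-isopropoxyphenyl}propiolate | CC(C)Oc1ccc(C#CC(=O)OC)cc1-c1c(-c2ccc(OC(C)C)cc2)oc2cc(OC(C)C)cc(OC(C)C)c2c1=O | intermediate
18 | 3,5-dimethoxyphenol | COc1cc(O)cc(OC)c1 | starting material
19 | methyl (Z)-3-(3,5-dimethoxyphenoxy)-3-{3-[5,7-diisopropoxy-2-(4-isopropoxyphenyl)-4-oxo-4H-chromen-3-yl]-4-isopropoxyphenyl}acrylate (aryloxy cis to ester) | COC(=O)/C=C(\Oc1cc(OC)cc(OC)c1)c1ccc(OC(C)C)c(-c2c(-c3ccc(OC(C)C)cc3)oc3cc(OC(C)C)cc(OC(C)C)c3c2=O)c1 | intermediate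
20 | (Z)-3-(3,5-dimethoxyphenoxy)-3-{3-[5,7-diisopropoxy-2-(4-isopropoxyphenyl)-4-oxo-4H-chromen-3-yl]-4-isopropoxyphenyl}acrylic acid (aryloxy cis to carboxyl) | OC(=O)/C=C(\Oc1cc(OC)cc(OC)c1)c1ccc(OC(C)C)c(-c2c(-c3ccc(OC(C)C)cc3)oc3cc(OC(C)C)cc(OC(C)C)c3c2=O)c1 | intermediate
21 | mixed anhydride of acid 20 with trifluoroacetic acid, Z alkene (not isolated) | O=C(OC(=O)C(F)(F)F)/C=C(\Oc1cc(OC)cc(OC)c1)c1ccc(OC(C)C)c(-c2c(-c3ccc(OC(C)C)cc3)oc3cc(OC(C)C)cc(OC(C)C)c3c2=O)c1 | intermediate
22 | 2-{3-[5,7-diisopropoxy-2-(4-isopropoxyphenyl)-4-oxo-4H-chromen-3-yl]-4-isopropoxyphenyl}-5,7-dimethoxy-4H-chromen-4-one | COc1cc(OC)c2c(=O)cc(-c3ccc(OC(C)C)c(-c4c(-c5ccc(OC(C)C)cc5)oc5cc(OC(C)C)cc(OC(C)C)c5c4=O)c3)oc2c1 | intermediate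
23 | 5-hydroxy-2-{4-hydroxy-3-[5,7-dihydroxy-2-(4-hydroxyphenyl)-4-oxo-4H-chromen-3-yl]phenyl}-7-methoxy-4H-chromen-4-one (CNP0254254.0) | COc1cc(O)c2c(=O)cc(-c3ccc(O)c(-c4c(-c5ccc(O)cc5)oc5cc(O)cc(O)c5c4=O)c3)oc2c1 | target

**Step count and risks**

Total steps: 13. Longest linear sequence: 12 steps (steps 1–4 and 6–13); step 5 is a one-step side branch.

Steps most likely to fail:

Step 12. The mixed anhydride may acylate too slowly because its acyl carbon is deactivated by the vinylogous aryloxy and aryl donors. The trifluoroacetic acid released may also protonate the enol ether and expel 3,5-dimethoxyphenol before ring closure. The fallback closes ring C at O1–C2 instead. It sets out from bromide 12: methoxycarbonylation (Pd(OAc)2, Xantphos, CO 1 atm, Et3N, MeOH/toluene, 80 °C) should give methyl 3-[5,7-diisopropoxy-2-(4-isopropoxyphenyl)-4-oxo-4H-chromen-3-yl]-4-isopropoxybenzoate F1. Claisen condensation of this ester with the lithium dianion of purchased 2′-hydroxy-4′,6′-dimethoxyacetophenone (LiN(SiMe3)2, THF, −78 °C → rt) should give the 1,3-diketone F2. Cyclodehydration (p-TsOH·H2O, toluene, 90 °C) returns to the route at 22.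

Step 3. Hot BF3·OEt2 may ionise the boron-complexed isopropyl ether, after which the freed phenol would lactonise or condense with the new ketone to a benzofuran; over-acylation of phloroglucinol is a lesser concern. The fallback is a Hoesch reaction at 0 °C, setting out from acid 4. Oxalyl chloride (cat. DMF, CH2Cl2) gives 2-(5-bromo-2-isopropoxyphenyl)acetyl chloride F3, aqueous ammonia gives 2-(5-bromo-2-isopropoxyphenyl)acetamide F4, and TFAA/pyridine dehydrates it to 2-(5-bromo-2-isopropoxyphenyl)acetonitrile F5. The nitrile and phloroglucinol 5 with dry HCl and ZnCl2 in Et2O at 0 °C should give the ketiminium chloride F6, which hot water hydrolyses, returning to the route at 6.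

Step 6. The O-to-C acyl transfer must form a bond at a benzylic carbon flanked by an ortho-isopropoxyphenyl ring and a 2,6-dioxygenated aroyl group; it may stall at the ester or revert to 7 by ester cleavage. The fallback builds the pyranone at the flavanone oxidation level, setting out from 7. Piperidine-catalysed condensation with purchased 4-isopropoxybenzaldehyde (EtOH, reflux; Knoevenagel condensation then oxa-Michael closure) should give trans-3-(5-bromo-2-isopropoxyphenyl)-5,7-diisopropoxy-2-(4-isopropoxyphenyl)chroman-4-one F7 (racemic; either diastereomer converges). Dehydrogenation with DDQ in 1,4-dioxane at reflux returns to the route at 12 and makes step 5 unnecessary.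

**Further compounds**

F1 | step 12 | methyl 3-[5,7-diisopropoxy-2-(4-isopropoxyphenyl)-4-oxo-4H-chromen-3-yl]-4-isopropoxybenzoate | COC(=O)c1ccc(OC(C)C)c(-c2c(-c3ccc(OC(C)C)cc3)oc3cc(OC(C)C)cc(OC(C)C)c3c2=O)c1
F2 | step 12 | 1-(2-hydroxy-4,6-dimethoxyphenyl)-3-{3-[5,7-diisopropoxy-2-(4-isopropoxyphenyl)-4-oxo-4H-chromen-3-yl]-4-isopropoxyphenyl}propane-1,3-dione | COc1cc(O)c(C(=O)CC(=O)c2ccc(OC(C)C)c(-c3c(-c4ccc(OC(C)C)cc4)oc4cc(OC(C)C)cc(OC(C)C)c4c3=O)c2)c(OC)c1
F3 | step 3 | 2-(5-bromo-2-isopropoxyphenyl)acetyl chloride | O=C(Cl)Cc1cc(Br)ccc1OC(C)C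
F4 | step 3 | 2-(5-bromo-2-isopropoxyphenyl)acetamide | NC(=O)Cc1cc(Br)ccc1OC(C)C
F5 | step 3 | 2-(5-bromo-2-isopropoxyphenyl)acetonitrile | N#CCc1cc(Br)ccc1OC(C)C
F6 | step 3 | 2-(5-bromo-2-isopropoxyphenyl)-1-(2,4,6-trihydroxyphenyl)ethan-1-iminium chloride | [Cl-].[NH2+]=C(Cc1cc(Br)ccc1OC(C)C)c1c(O)cc(O)cc1O
F7 | step 6 | trans-3-(5-bromo-2-isopropoxyphenyl)-5,7-diisopropoxy-2-(4-isopropoxyphenyl)chroman-4-one (racemic, one enantiomer drawn) | O=C1c2c(OC(C)C)cc(OC(C)C)cc2O[C@H](c2ccc(OC(C)C)cc2)[C@H]1c1cc(Br)ccc1OC(C)C
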